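**Retrosynthetic overview**

- The target is epiafzelechin-(4β→6)-epicatechin with the gallate on O3 of the lower unit. The last step is one global hydrogenolysis that removes ten benzyl ethers and a C8 bromine and reduces an azide, so that a 4-aminobutanoate on the upper O3 cyclises off as a lactam.
- Ring C of the upper unit is disconnected at C4a–C4 and C2–C3: a cationic [4+2] (oxa-Povarov type) between an aryl oxocarbenium ion and an (E)-vinyl ester on C6 of the lower unit. The oxocarbenium ion comes from a mixed acetal of 4-(benzyloxy)benzaldehyde and 3,5-bis(benzyloxy)phenol.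
- The enabling feature: in upper ring C, O1 is an aryl ether oxygen on the symmetric 5,7-dioxygenated ring A (C8a–O1, nucleophilic ortho carbon C4a). C4 is benzylic to the lower ring A carbon C6, which lies between O5 and O7 and para to O1. C2 can therefore be an oxocarbenium carbon and C4 a stabilised cation, while C3 carries its oxygen as an ester.
- The vinyl ester comes from the C6 aldehyde (boron-Wittig, then copper-catalysed acyloxylation). The aldehyde comes from (−)-epicatechin by benzylation, C8 bromination (blocking group), galloylation and C6 formylation.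
- Ring order: all aromatic rings and the lower ring C are bought; upper ring C is the only ring formed, in the key step.

Key step: step 9

Remark: the sense of induction of the chiral acid in step 9 cannot be predicted with confidence; the enantiomer that delivers 20 is fixed in a trial. All compounds marked as starting materials are assumed to be commercial.

**Route**

Step 1
Reactants: 1 (−)-epicatechin
Product: 2 5,7,3',4'-tetra-O-benzyl-(−)-epicatechin
Conditions: BnBr, K2CO3, DMF, 0 °C to rt, argon
Reagents that add atoms: benzyl bromide, BrCc1ccccc1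
Why: Williamson etherification of the four phenols with a carbonate base leaves the secondary 3-OH free, and low temperature under argon limits base-induced epimerisation at C2.

Step 2
Reactants: 2 5,7,3',4'-tetra-O-benzyl-(−)-epicatechin
Product: 3 8-bromo-5,7,3',4'-tetra-O-benzyl-(−)-epicatechin
Conditions: N-bromosuccinimide (1.0 equiv), CH2Cl2, −78 °C to rt
Reagents that add atoms: N-bromosuccinimide, O=C1CCC(=O)N1Br
Why: Electrophilic aromatic bromination should go to C8, the more reactive of the two free ring A positions of 5,7-di-O-benzyl flavan-3-ols, and the bromine then blocks C8 for the rest of the route.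

Step 3
Reactants: 3 8-bromo-5,7,3',4'-tetra-O-benzyl-(−)-epicatechin; 4 3,4,5-tris(benzyloxy)benzoic acid
Product: 5 8-bromo-5,7,3',4'-tetra-O-benzyl-(−)-epicatechin 3-O-[3,4,5-tris(benzyloxy)benzoate]
Conditions: N,N'-dicyclohexylcarbodiimide (DCC), 4-(dimethylamino)pyridine (DMAP, cat.), CH2Cl2, rt
Reagents that add atoms: none
Why: Steglich esterification acylates the axial 3-OH without touching the stereocentres.

Step 4
Reactants: 5 8-bromo-5,7,3',4'-tetra-O-benzyl-(−)-epicatechin 3-O-[3,4,5-tris(benzyloxy)benzoate]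
Product: 7 8-bromo-6-formyl-5,7,3',4'-tetra-O-benzyl-(−)-epicatechin 3-O-[3,4,5-tris(benzyloxy)benzoate], via C6 iminium chloride 6 (not isolated)
Conditions: POCl3, DMF, 1,2-dichloroethane, 0 to 70 °C; then aqueous sodium acetate
Reagents that add atoms: N,N-dimethylformamide, CN(C)C=O; water, O
Why: Vilsmeier–Haack formylation should take the only free ring A position, C6, which is activated by two ortho benzyloxy groups, while the ester-deactivated galloyl ring and the catechol diether ring B are much less reactive.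

Step 5
Reactants: 7 8-bromo-6-formyl-5,7,3',4'-tetra-O-benzyl-(−)-epicatechin 3-O-[3,4,5-tris(benzyloxy)benzoate]; 8 bis(pinacolatoboryl)methane
Product: 10 potassium (E)-alkenyltrifluoroborate (C6 carries (E)-CH=CH–BF3K), via alkenyl pinacol boronate 9 (not isolated)
Conditions: lithium 2,2,6,6-tetramethylpiperidide and 8, THF, 0 °C; 7 added at −78 °C, then rt; then aqueous KHF2, MeOH, rt
Reagents that add atoms: potassium hydrogen difluoride, F.[F-].[K+]
Why: The boron-Wittig reaction (addition of the α-boryl carbanion to the aldehyde, then syn B–O elimination) should give the (E)-alkenylboronate, and KHF2 converts it into a crystallisable trifluoroborate; the carbanion adds to the aldehyde faster than to the ester at −78 °C.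

Step 6
Reactants: 10 potassium (E)-alkenyltrifluoroborate; 11 4-azidobutanoic acid
Product: 12 (E)-vinyl ester (C6 carries (E)-CH=CH–O–CO–(CH2)3N3)
Conditions: CuBr (10 mol%), DMAP (20 mol%), 4 Å molecular sieves, O2 (1 atm), MeCN/CH2Cl2, 40 °C
Reagents that add atoms: none
Why: Chan–Lam-type oxidative copper-catalysed C–O coupling of an alkenyltrifluoroborate with a carboxylic acid should give the enol ester with retention of the E geometry; the aryl bromide and the azide are inert under these conditions.

Step 7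
Reactants: 13 4-(benzyloxy)benzaldehyde
Product: 14 1-(benzyloxy)-4-(dimethoxymethyl)benzene
Conditions: HC(OMe)3, p-toluenesulfonic acid (cat.), MeOH, rt; Et3N quench
Reagents that add atoms: trimethyl orthoformate, COC(OC)OC
Why: Acid-catalysed acetalisation driven by the orthoformate as water scavenger.

Step 8
Reactants: 14 1-(benzyloxy)-4-(dimethoxymethyl)benzene; 15 3,5-bis(benzyloxy)phenol
Product: 17 racemic mixed acetal 1,3-bis(benzyloxy)-5-{[4-(benzyloxy)phenyl](methoxy)methoxy}benzene, via α-chloro ether 16 (not isolated)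
Conditions: acetyl chloride, CH2Cl2, 0 °C to rt, volatiles removed; then 15 and NaH, THF, −78 to 0 °C; chromatography on Et3N-deactivated silica
Reagents that add atoms: none
Why: Acetyl chloride exchanges one methoxy group for chloride, and the sodium phenoxide is then O-alkylated in a Williamson-type reaction, as in methoxymethyl ether formation on phloroglucinol ethers; the acetal carbon is racemic but becomes planar in step 9.

Step 9
Reactants: 12 (E)-vinyl ester; 17 racemic mixed acetal
Product: 20 8-bromo-deca-O-benzyl-3-O-(4-azidobutanoyl)epiafzelechin-(4β→6)-epicatechin 3-O-gallate (upper unit 2,3-cis-3,4-trans), via aryl oxocarbenium ion 18 (not isolated), via benzylic cation 19 (not isolated)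
Conditions: 3,3'-bis(2,4,6-triisopropylphenyl)-1,1'-binaphthyl-2,2'-diyl N-triflylphosphoramide (10 mol%, the enantiomer that gives the 2R,3R upper unit), 5 Å molecular sieves, CH2Cl2/toluene, −60 °C, slow addition of 17 (1.3 equiv) to 12; Et3N quench
Reagents that add atoms: none
Why: Proposed new method: the chiral acid ionises acetal 17 (loss of MeOH) to the E-configured aryl oxocarbenium ion 18, a cationic 2-oxadiene C4a=C8a–O1=C2; the vinyl ester of 12 attacks C2 with its oxygen-bearing carbon (future C3), the benzylic cation 19 at future C4 is captured by the ortho carbon C4a of the 3,5-dibenzyloxyphenyl ether, and proton loss restores ring A and the acid. The closest known reaction type is the oxa-Povarov reaction of aryl oxocarbenium ions with styrenes to give 2,4-disubstituted chromans, which is not known for a β-acyloxystyrene or under a chiral acid; chiral Brønsted acid control of oxocarbenium additions to aryl alkenes is the model for the ion pair. Ring C of the upper unit closes as a polar stepwise [4+2]: intermolecular Prins-type C2–C3 bond formation, then a six-membered Friedel–Crafts closure C4–C4a. C2 and C3 arise together in the first bond formation, in which the E-oxocarbenium ion holds the 4-benzyloxyphenyl group outside, the small acyloxy group lies endo over the O1=C2 cation and the bulky di-ortho-substituted lower aryl group lies exo, which gives the 2,3-cis relation; the absolute sense (2R,3R) is imposed by the chiral phosphoramide anion, since the stereocentres of the lower unit are too remote to bias the faces. C4 follows from the E geometry of the vinyl ester (suprafacial addition, 3,4-trans), and the same result is expected if cation 19 has time to rotate, because the 4-aryl group then closes quasi-axial, anti to the axial 3-acyloxy group and away from the peri C5 benzyloxy group. The step needs attack at the oxygen-bearing alkene carbon (secured by the 2,4,6-trioxygenated ring A of the lower unit, a far stronger donor than the ester oxygen), a single closure site (the two ortho carbons of ring A in 17 are equivalent) and no arylation at C8 of the lower unit (blocked by bromine).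

Step 10
Reactants: 20 8-bromo-deca-O-benzyl-3-O-(4-azidobutanoyl)epiafzelechin-(4β→6)-epicatechin 3-O-gallate
Product: 22 epiafzelechin-(4β→6)-epicatechin 3-O-gallate (gallate on the lower unit; the target), via amino ester 21 (not isolated)
Conditions: H2 (1 atm), Pd(OH)2/C, Et3N, THF/MeOH, rt; filtration under argon, then 40 °C; Sephadex LH-20
Reagents that add atoms: none
Why: Hydrogenolysis should cleave the ten benzyl ethers, remove the C8 bromine and reduce the azide; the resulting 4-aminobutanoate then lactamises (assisted cleavage, 5-exo-trig acyl transfer) to free the upper 3-OH, while the gallate ester and all stereocentres stay untouched.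

**Compound list**

1 | (−)-epicatechin, (2R,3R)-2-(3,4-dihydroxyphenyl)chromane-3,5,7-triol | O[C@@H]1Cc2c(cc(O)cc2O)O[C@@H]1c1ccc(O)c(O)c1 | starting material
2 | 5,7,3',4'-tetra-O-benzyl-(−)-epicatechin | O[C@@H]1Cc2c(cc(OCc3ccccc3)cc2OCc2ccccc2)O[C@@H]1c1ccc(OCc2ccccc2)c(OCc2ccccc2)c1 | intermediate
3 | 8-bromo-5,7,3',4'-tetra-O-benzyl-(−)-epicatechin | O[C@@H]1Cc2c(c(Br)c(OCc3ccccc3)cc2OCc2ccccc2)O[C@@H]1c1ccc(OCc2ccccc2)c(OCc2ccccc2)c1 | intermediate
4 | 3,4,5-tris(benzyloxy)benzoic acid | OC(=O)c1cc(OCc2ccccc2)c(OCc2ccccc2)c(OCc2ccccc2)c1 | starting material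
5 | 8-bromo-5,7,3',4'-tetra-O-benzyl-(−)-epicatechin 3-O-[3,4,5-tris(benzyloxy)benzoate] | O=C(O[C@@H]1Cc2c(c(Br)c(OCc3ccccc3)cc2OCc2ccccc2)O[C@@H]1c1ccc(OCc2ccccc2)c(OCc2ccccc2)c1)c1cc(OCc2ccccc2)c(OCc2ccccc2)c(OCc2ccccc2)c1 | intermediate
6 | C6 iminium chloride: 5 with CH=N(+)Me2 at C6, chloride counter-ion | O=C(O[C@@H]1Cc2c(c(Br)c(OCc3ccccc3)c(C=[N+](C)C)c2OCc2ccccc2)O[C@@H]1c1ccc(OCc2ccccc2)c(OCc2ccccc2)c1)c1cc(OCc2ccccc2)c(OCc2ccccc2)c(OCc2ccccc2)c1.[Cl-] | intermediate
7 | 8-bromo-6-formyl-5,7,3',4'-tetra-O-benzyl-(−)-epicatechin 3-O-[3,4,5-tris(benzyloxy)benzoate] | O=C(O[C@@H]1Cc2c(c(Br)c(OCc3ccccc3)c(C=O)c2OCc2ccccc2)O[C@@H]1c1ccc(OCc2ccccc2)c(OCc2ccccc2)c1)c1cc(OCc2ccccc2)c(OCc2ccccc2)c(OCc2ccccc2)c1 | intermediate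
8 | bis(pinacolatoboryl)methane | CC1(C)OB(CB2OC(C)(C)C(C)(C)O2)OC1(C)C | starting material
9 | alkenyl pinacol boronate: 5 with (E)-CH=CH–B(pinacolato) at C6 | O=C(O[C@@H]1Cc2c(c(Br)c(OCc3ccccc3)c(/C=C/B3OC(C)(C)C(C)(C)O3)c2OCc2ccccc2)O[C@@H]1c1ccc(OCc2ccccc2)c(OCc2ccccc2)c1)c1cc(OCc2ccccc2)c(OCc2ccccc2)c(OCc2ccccc2)c1 | intermediate
10 | potassium (E)-alkenyltrifluoroborate: 5 with (E)-CH=CH–BF3K at C6 | O=C(O[C@@H]1Cc2c(c(Br)c(OCc3ccccc3)c(/C=C/[B-](F)(F)F)c2OCc2ccccc2)O[C@@H]1c1ccc(OCc2ccccc2)c(OCc2ccccc2)c1)c1cc(OCc2ccccc2)c(OCc2ccccc2)c(OCc2ccccc2)c1.[K+] | intermediate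
11 | 4-azidobutanoic acid | OC(=O)CCCN=[N+]=[N-] | starting material
12 | (E)-vinyl ester: 5 with (E)-CH=CH–O–CO–(CH2)3N3 at C6 | O=C(O[C@@H]1Cc2c(c(Br)c(OCc3ccccc3)c(/C=C/OC(=O)CCCN=[N+]=[N-])c2OCc2ccccc2)O[C@@H]1c1ccc(OCc2ccccc2)c(OCc2ccccc2)c1)c1cc(OCc2ccccc2)c(OCc2ccccc2)c(OCc2ccccc2)c1 | intermediate
13 | 4-(benzyloxy)benzaldehyde | O=Cc1ccc(OCc2ccccc2)cc1 | starting material
14 | 1-(benzyloxy)-4-(dimethoxymethyl)benzene | COC(OC)c1ccc(OCc2ccccc2)cc1 | intermediate
15 | 3,5-bis(benzyloxy)phenol | Oc1cc(OCc2ccccc2)cc(OCc2ccccc2)c1 | starting material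
16 | racemic 1-(benzyloxy)-4-[chloro(methoxy)methyl]benzene | COC(Cl)c1ccc(OCc2ccccc2)cc1 | intermediate
17 | racemic 1,3-bis(benzyloxy)-5-{[4-(benzyloxy)phenyl](methoxy)methoxy}benzene | COC(Oc1cc(OCc2ccccc2)cc(OCc2ccccc2)c1)c1ccc(OCc2ccccc2)cc1 | intermediate
18 | (E)-[4-(benzyloxy)benzylidene][3,5-bis(benzyloxy)phenyl]oxonium ion, counter-ion the chiral phosphoramide anion | C(c1ccccc1)Oc1cc(OCc2ccccc2)cc(c1)/[O+]=C/c1ccc(OCc2ccccc2)cc1 | intermediate
19 | open-chain benzylic cation: C2–C3 bond formed (2R,3R), cationic future C4 on C6 of the lower unit, ring C not yet closed | C(c1ccccc1)Oc1cc(OCc2ccccc2)cc(c1)O[C@H](c1ccc(OCc2ccccc2)cc1)[C@@H]([CH+]c1c(OCc2ccccc2)c(Br)c2O[C@H](c3ccc(OCc4ccccc4)c(OCc4ccccc4)c3)[C@H](OC(=O)c3cc(OCc4ccccc4)c(OCc4ccccc4)c(OCc4ccccc4)c3)Cc2c1OCc1ccccc1)OC(=O)CCCN=[N+]=[N-] | intermediate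
20 | 8-bromo-deca-O-benzyl-3-O-(4-azidobutanoyl)epiafzelechin-(4β→6)-epicatechin 3-O-gallate: upper unit 5,7,4'-tri-O-benzyl, 2,3-cis-3,4-trans; lower unit as in 5 | O=C(O[C@@H]1Cc2c(c(Br)c(OCc3ccccc3)c([C@H]3c4c(OCc5ccccc5)cc(OCc5ccccc5)cc4O[C@H](c4ccc(OCc5ccccc5)cc4)[C@@H]3OC(=O)CCCN=[N+]=[N-])c2OCc2ccccc2)O[C@@H]1c1ccc(OCc2ccccc2)c(OCc2ccccc2)c1)c1cc(OCc2ccccc2)c(OCc2ccccc2)c(OCc2ccccc2)c1 | intermediate
21 | amino ester: the target carrying a 4-aminobutanoate on the upper O3 | O=C(O[C@@H]1Cc2c(cc(O)c([C@H]3c4c(O)cc(O)cc4O[C@H](c4ccc(O)cc4)[C@@H]3OC(=O)CCCN)c2O)O[C@@H]1c1ccc(O)c(O)c1)c1cc(O)c(O)c(O)c1 | intermediate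
22 | epiafzelechin-(4β→6)-epicatechin 3-O-gallate: upper unit (2R,3R,4S), lower unit (2R,3R), gallate on the lower O3 | O=C(O[C@@H]1Cc2c(cc(O)c([C@H]3c4c(O)cc(O)cc4O[C@H](c4ccc(O)cc4)[C@@H]3O)c2O)O[C@@H]1c1ccc(O)c(O)c1)c1cc(O)c(O)c(O)c1 | target

**Step count and risks**

Total step count: 10. Longest linear sequence: 8 steps (steps 1, 2, 3, 4, 5, 6, 9 and 10, from (−)-epicatechin).

The three steps most likely to fail:

1. Step 9 (Proposed new method). What may go wrong:
   - poor endo/exo discrimination, giving the 2,3-trans diastereomer;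
   - weak facial control by the chiral anion, giving the mirror-image upper unit;
   - acid-induced oligomerisation of the electron-rich styrene;
   - self-arylation of the acetal or over-alkylation of the product at its free ring A positions.

   Fallback (known chemistry, sets out from 5 and comes back at 22): commercial (−)-epiafzelechin would be benzylated (BnBr, K2CO3, DMF) to 5,7,4'-tri-O-benzyl-(−)-epiafzelechin F1. Benzylic oxidation at C4 with 2,3-dichloro-5,6-dicyano-1,4-benzoquinone (DDQ) and ethylene glycol in CH2Cl2 should give 4β-(2-hydroxyethoxy)-5,7,4'-tri-O-benzylepiafzelechin F2. Trimethylsilyl triflate (Me3SiOTf) in CH2Cl2 at −78 °C with an excess of 5 should ionise F2 to the C4 cation. C6 of 5 (C8 being blocked) attacks this cation anti to the 3-OH, giving the 8-bromo-deca-O-benzyl dimer with free upper 3-OH F3. Hydrogenolysis of F3 under the conditions of step 10 should give 22.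

2. Step 6. What may go wrong: protodeboronation, oxidative homocoupling, oxidation of the electron-rich alkene under O2 and copper, or loss of the alkene geometry.

   Fallback (sets out from 7 and comes back at 12): Wittig methoxymethylenation of 7 (Ph3P=CHOMe from the phosphonium chloride and KN(SiMe3)2, THF) should give the methyl enol ether F4 as an E/Z mixture. Mild hydrolysis (oxalic acid, wet THF) gives the arylacetaldehyde F5. O-acylation of its potassium enolate (KN(SiMe3)2, THF, −78 °C) with 4-azidobutanoyl chloride gives the enol ester as an E/Z mixture, from which 12 is separated by chromatography.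

3. Step 8. What may go wrong: C-alkylation of the ambident phenoxide at the ring carbons, and hydrolysis of the labile mixed acetal during isolation.

   Fallback (sets out from 15 and comes back at 17): Williamson etherification of 15 with 4-(benzyloxy)benzyl chloride (K2CO3, DMF) gives 3,5-bis(benzyloxy)phenyl 4-(benzyloxy)benzyl ether F6. Oxidation with DDQ in dry CH2Cl2/MeOH over 4 Å molecular sieves (hydride abstraction from the p-alkoxybenzyl position, capture of the oxocarbenium ion by methanol) should give 17.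

**Further compounds**

F1 | step 9 | 5,7,4'-tri-O-benzyl-(−)-epiafzelechin | O[C@@H]1Cc2c(cc(OCc3ccccc3)cc2OCc2ccccc2)O[C@@H]1c1ccc(OCc2ccccc2)cc1
F2 | step 9 | 4β-(2-hydroxyethoxy)-5,7,4'-tri-O-benzylepiafzelechin | OCCO[C@H]1c2c(OCc3ccccc3)cc(OCc3ccccc3)cc2O[C@H](c2ccc(OCc3ccccc3)cc2)[C@@H]1O
F3 | step 9 | 8-bromo-deca-O-benzyl-epiafzelechin-(4β→6)-epicatechin 3-O-gallate with free upper 3-OH | O=C(O[C@@H]1Cc2c(c(Br)c(OCc3ccccc3)c([C@H]3c4c(OCc5ccccc5)cc(OCc5ccccc5)cc4O[C@H](c4ccc(OCc5ccccc5)cc4)[C@@H]3O)c2OCc2ccccc2)O[C@@H]1c1ccc(OCc2ccccc2)c(OCc2ccccc2)c1)c1cc(OCc2ccccc2)c(OCc2ccccc2)c(OCc2ccccc2)c1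
F4 | step 6 | methyl enol ether: 5 with CH=CH–OMe at C6 (E/Z mixture) | O=C(O[C@@H]1Cc2c(c(Br)c(OCc3ccccc3)c(C=COC)c2OCc2ccccc2)O[C@@H]1c1ccc(OCc2ccccc2)c(OCc2ccccc2)c1)c1cc(OCc2ccccc2)c(OCc2ccccc2)c(OCc2ccccc2)c1
F5 | step 6 | arylacetaldehyde: 5 with CH2–CHO at C6 | O=C(O[C@@H]1Cc2c(c(Br)c(OCc3ccccc3)c(CC=O)c2OCc2ccccc2)O[C@@H]1c1ccc(OCc2ccccc2)c(OCc2ccccc2)c1)c1cc(OCc2ccccc2)c(OCc2ccccc2)c(OCc2ccccc2)c1
F6 | step 8 | 3,5-bis(benzyloxy)phenyl 4-(benzyloxy)benzyl ether | C(Oc1cc(OCc2ccccc2)cc(OCc2ccccc2)c1)c1ccc(OCc2ccccc2)cc1
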